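The readings stem from a simulated flask for an exercise; scatter was added.

- Target in the east run gives the easy step: it falls from 0.0588 M at 3.2 h to 0.0537 M at 5.4 h. At that pace target lasts 24.2 h, a reading that carries the scatter; this is the drain lifetime, the hours in which target shrinks by the factor e.

| flask | substrate | partner | time |
|---|---|---|---|
| north-east | 0.100 M | 0.300 M |  |
| south | 0.0600 M | 0.260 M |  |
| north-west | 0.300 M | 0.300 M |  |
| east | 0.100 M | 0.900 M |  |
| north | 0.100 M | 0.300 M | 22 h |

| run | time / h | [target] / M |
|---|---|---|
| north-east run | 1.1 | 0.0163 |
| north-east run | 2.2 | 0.0264 |
| north-east run | 3.2 | 0.0286 |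
| north-east run | 4.3 | 0.0329 |
| north-east run | 5.4 | 0.0345 |
| south run | 1.1 | 0.0103 |
| south run | 2.2 | 0.0167 |
| south run | 3.2 | 0.0176 |
| south run | 4.3 | 0.0227 |
| south run | 5.4 | 0.0208 |
| north-west run | 1.1 | 0.0375 |
| north-west run | 2.2 | 0.0506 |
| north-west run | 3.2 | 0.0553 |
| north-west run | 4.3 | 0.0586 |
| north-west run | 5.4 | 0.0595 |
| east run | 1.1 | 0.0451 |
| east run | 2.2 | 0.0570 |
| east run | 3.2 | 0.0588 |
| east run | 4.3 | 0.0573 |
| east run | 5.4 | 0.0537 |

(readings scatter by 0.001 M)

1. apparent order in [substrate] of the starting rate, round the charge of the north-east run (the rate where two percent of its substrate have turned into target) (one fixed amount of target, the same in the runs compared)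
2. apparent order in [partner] of the starting rate, round the charge of the north-east run (the rate where two percent of its substrate have turned into target)
3. target in the north run at 22 h, as a share of the substrate charged

- Overall: substrate + partner -> target.
- Constant volume, constant temperature.
- A reading of a species includes what of it is bound.
- "The second partner" is partner.
- An order is taken over about fifteen percent of the charge, up and down.

- The north flask has the charge of the north-east run, so its reckoning starts from the last north-east reading, 0.0345 M at 5.4 h, with 16.6 h still to count.
- Fast extreme: target in the north flask drains with the east lifetime. The remaining hours are 0.686 lifetimes, which leaves 17.4% of the substrate charged.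
- Slow extreme: the drain goes strictly with the partner charge. The north flask holds less partner than the east run, so the lifetime stretches to 72.7 h. That is 0.228 lifetimes, which leaves 27.5%.
- With less partner, the north flask should sit above the fast extreme, while strict proportion is an assumption that the runs do not test. This reckoning therefore commits to the middle, 22.4%.
- The forecast gives orders of 0.9 in substrate and 1.1 in partner, and 25% for the north run, with the remark “The east run's decline suggests a drain of a few percent per hour”.
- The flask gives orders of 1.0 and 1.1, and the north run gives 24.2%, inside the span of the two extremes.

    2 partner ⇌ reagent dimer, settled at all times (74.30 L mol⁻¹)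
    substrate + reagent dimer → target + partner (1.883 L mol⁻¹ h⁻¹)
    target + partner → side product (1.044 L mol⁻¹ h⁻¹)
    2 substrate → homo dimer (2.840 L mol⁻¹ h⁻¹)

- In the north run, target stands at 24.2% with both losses acting: taking away the passing of target and partner into side product lifts it to 49.8%, and taking away the passing of two substrate into homo dimer lifts it to 54.4%. At the charge of the north run, the reagent dimer equilibrium leaves 0.0417 M of partner unbound, and the step to side product then gives target a lifetime of 23.0 h, shorter than the east lifetime of 24.2 h and than the stretched one of 72.7 h.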